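**Assumption:** the target carries no descriptor for the C1–C1' axis, so the route is planned for the four stereogenic carbons only; rotamers about the axis, should they not interconvert, are taken as they form and separated at the end if needed.

Numbering used throughout: each half is a 5,6,7,8-tetrahydronaphthalen-2-ol joined to the other through C1 (C2 OH, C3 methyl, C5 isopropyl, C8 methyl; C4a and C8a are the ring-fusion carbons).

## Analysis of the target

The target is a C30 biaryl made of two identical cadinane-type phenols (5,6,7,8-tetrahydronaphthalen-2-ols) linked C1–C1'. Each benzene ring is pentasubstituted (only C4–H is left). The biaryl bond is flanked by four ortho substituents: two hydroxyls and the two ring-fusion carbons C8a and C8a', whose C8 methyl groups lie peri to the axis. There are four stereogenic carbons, (5S,8S,5'S,8'S). In each half the two benzylic centres are 1,4-related across the saturated ring and cis, and the two halves are homotopic, so there are two stereochemical problems, each to be solved twice. The electron-rich hindered phenols are sensitive to oxidants, and the tertiary benzylic C–H bonds at C5 and C8 are sensitive to dehydrogenating agents, which could carry a half on to a naphthalene. The hard points are the crowded biaryl bond, the substitution pattern of two pentasubstituted arenes, and the remote cis relationship of C5 and C8. The strategy rests on two features. The carbocycle C8a–C8–C7–C6–C5–C4a with its methyl and isopropyl groups is the six-membered ring of (R)-carvone, whose stereocentre becomes C5. The remaining carbons, C4–C3(CH3)–C2(O)–C1–C1'–C2'(O)–C3'(CH3)–C4', form one symmetrical eight-carbon 1,4-diketone chain with an isopropenyl group at each end.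

## Retrosynthetic reasoning

**11 to 10.** The two C8 stereocentres are removed first by drawing C7=C8 double bonds in both halves. C8 is the only stereocentre that the chiral pool does not supply. A trisubstituted aryl alkene inside a six-membered ring is a good substrate for face-selective hydrogenation, and C5 in the same ring already differentiates the two faces. The forward step must add hydrogen to C7=C8 anti to the C5 isopropyl group, twice.

**10 to 9 to 8.** Each phenol ring of 10 is the enol form of a cross-conjugated cyclohexadienone that still has hydrogen at C4a. Removing the C3=C4 unsaturation leads to the bis-dienone 8 (C2=O, C1=C8a, C8=C7 in each half). Compound 8 is a constitutional isomer of 11, so it could aromatise by simple double-bond migration, but that would create C8 by an uncontrolled protonation. The forward route therefore introduces C3=C4 deliberately, through the silyl enol ether 9, so that the ring aromatises while C7=C8 stays in place. The gain is that the arene problem becomes carbonyl chemistry.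

**8 to 2 and 6.** The C1=C8a and C4–C4a bonds are cut in both halves (Robinson annulation transform, applied twice). These four bonds divide 8 exactly into two terpene rings 2 and the linear bis-enone 6. The crowded C1–C1' bond is never made by a coupling, because it is the central CH2–CH2 bond of 6. The C3 methyl and the C2 oxygen arrive already in place, so no arene regiochemistry has to be controlled. The forward reaction needs the alpha'-enolate of 2 to add to both enone termini of 6, and then each central methylene of the resulting 1,4-diketone to condense onto a ring carbonyl.

**2 to 1; 6 to 4 and 5; 4 to 3.** Enone 2 is 1 with the isopropenyl group saturated. The two acyl–alkenyl bonds of 6 are cut to the bis(N-methoxy-N-methylamide) 4 and two equivalents of the alkenyl Grignard reagent 5, and 4 comes from the diacid chloride 3. All three are short, routine operations, so the risk of the route sits in the annulation.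

## Alternatives that were turned down

**Alternative 1: double 6-exo Heck closure at C8a.**
- Disconnection: C8a–C8 in both halves.
- Forward key step: the open-chain biaryl bis(triflate) A2 would cyclise under a zerovalent palladium catalyst with a bulky trialkylphosphine. Each aryl–palladium adds 6-exo to its terminal alkene and beta-hydride elimination gives the bis(8-methylidene) compound A1.
- For it: a 6-exo Heck closure is one of the most dependable ring closures, and on the single ring-forming event it is more predictable than the annulation chosen here.
- Against it: A2 is itself the hard part. It needs the tetra-ortho-substituted biaryl, two benzylic isopropyl stereocentres made by asymmetric synthesis, and a triflate at the most shielded position of each ring, where oxidative addition is slow. C8 is still set by a late hydrogenation, now of a 1,1-disubstituted exocyclic alkene, which gives less facial discrimination and which palladium hydride can move into the ring. Two methyl ethers must be cleaved at the end.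
- Comparison: roughly twice the step count of the chosen route, with the same open question at C8.

**Alternative 2: silicon-bridged double [2+2+2] benzannulation.**
- Disconnection: C4a–C8a, C1–C2 and C3–C4 in each half.
- Forward key step: tetrayne A4 and bis(alkynyl)silane A5 would undergo two cyclotrimerisations under a cationic rhodium–bisphosphine catalyst to give silafluorene A3. A Tamao–Fleming oxidation of both C–Si bonds would then give the diol.
- For it: both C5 and C8 are fixed before any ring exists, so no late hydrogenation is needed, and a chiral ligand could in principle control the axis. On stereocontrol at C8 it is stronger than the chosen route.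
- Against it: A4 carries four propargylic stereocentres that must all be made by asymmetric synthesis. The central 1,3-diyne has to react once at each alkyne with the tethered silane diyne, in competition with self-trimerisation, and the diaryl silane must then be cleaved twice.
- Comparison: the chosen route gives up early control of C8 and in exchange takes C5 from the chiral pool and reaches the key step in three steps.

**Alternative 3: double Diels–Alder on a diynedione.**
- Disconnection: C1–C8a and C2–C3 in each half.
- Forward key step: two molecules of the chiral-pool diene A8 would add to diynedione A7, and a quinone oxidant would aromatise the bis-cyclohexadiene to the diacetyl biaryl A6. Baeyer–Villiger oxidation and ester cleavage would follow.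
- For it: it is as convergent as the chosen route, and it brings both stereocentres of each half in with the diene, so it is stronger on C8.
- Against it: the regiochemistry of each cycloaddition depends on a weak bias, since both diene termini are alkyl-substituted. The second cycloaddition must create the crowded axis thermally. The quinone oxidant must aromatise the new rings without abstracting the benzylic hydrogens at C5 and C8. Two functional-group steps are needed to turn acetyl into hydroxyl. The allylic C8 centre of A8 can be lost by hydrogen shift.
- Comparison: in the chosen route the position of methyl and oxygen is fixed by the connectivity of 6, and the oxygen is at the right oxidation level from the start.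

Key step: step 4

## Route

Step 1
Reactants: 1 (R)-(−)-carvone
Product: 2 (5R)-2-methyl-5-(propan-2-yl)cyclohex-2-en-1-one (carvotanacetone)
Conditions: H2 (1 atm), RhCl(PPh3)3 (2 mol %), toluene, 25 °C
Reagents that add atoms: none
Why: Homogeneous hydrogenation with RhCl(PPh3)3 discriminates by alkene substitution: the 1,1-disubstituted isopropenyl group is reduced while the trisubstituted, conjugated ring alkene is left; the stereocentre is not touched and no new one is formed.

Step 2
Reactants: 3 succinyl chloride (butanedioyl dichloride)
Product: 4 N,N'-dimethoxy-N,N'-dimethylbutanediamide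
Conditions: MeNH(OMe)·HCl (2.2 equiv), pyridine (4.5 equiv), CH2Cl2, 0 → 25 °C
Reagents that add atoms: N,O-dimethylhydroxylamine hydrochloride, CNOC.Cl
Why: Nucleophilic acyl substitution at both acid chloride groups (Schotten–Baumann type) with pyridine as acid scavenger; slow addition at 0 °C keeps the 1,4-diacyl chloride from closing to cyclic by-products.

Step 3
Reactants: 4 N,N'-dimethoxy-N,N'-dimethylbutanediamide; 5 isopropenylmagnesium bromide (prop-1-en-2-ylmagnesium bromide)
Product: 6 2,7-dimethylocta-1,7-diene-3,6-dione
Conditions: 5 (2.4 equiv), THF, −78 → 0 °C; inverse quench into 1 M HCl at 0 °C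
Reagents that add atoms: none
Why: Weinreb ketone synthesis: each amide takes up one alkenyl Grignard and the magnesium-chelated tetrahedral intermediate survives until work-up, so no tertiary alcohol forms. Pouring the mixture into cold dilute acid protonates the liberated N,O-dimethylhydroxylamine before it can add to the new enones; 6 is kept cold with a trace of BHT and used at once.

Step 4
Reactants: 2 (5R)-2-methyl-5-(propan-2-yl)cyclohex-2-en-1-one (two equivalents react; 2.3 equiv used); 6 2,7-dimethylocta-1,7-diene-3,6-dione
Product: 8 (5S,5'S)-3,3',8,8'-tetramethyl-5,5'-di(propan-2-yl)-4,4',4a,4a',5,5',6,6'-octahydro-[1,1'-binaphthalene]-2,2'(3H,3'H)-dione (bis-dienone; C3/C4a epimer mixture), via bis-Michael tetraketone 7 (not isolated)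
Conditions: LiN(i-Pr)2 (2.2 equiv), THF, −78 °C; 6 (1.0 equiv), −78 °C; AcOH, −78 °C; then KOH, MeOH, 0 → 25 °C, argon
Reagents that add atoms: none
Why: This is a Robinson annulation run twice in one flask: LiN(i-Pr)2 removes the alpha'-hydrogen of 2 (ring C6, the future C4a) under kinetic control, and the cross-conjugated lithium dienolate adds in Michael fashion to the unsubstituted methylene terminus of each isopropenyl ketone of 6, forming both C4–C4a bonds; the closest known reaction is the alpha'-annulation of carvone-type enones with alkyl vinyl ketones. Protonation with acetic acid at −78 °C gives tetraketone 7 before the adduct enolate, which is nucleophilic at C3, can add to C7 of its own enone and form a bicyclo[2.2.2]octanone. In methanolic KOH each C2 ketone enolises toward the central methylene (C1) and closes its ring by a 6-(enolendo)-exo-trig aldol addition onto the ring carbonyl (C8a), and E1cB dehydration gives C1=C8a in conjugation with C8=C7; both rings close in this mode. The competing five-membered closure inside the 1,4-diketone starts from the C3 enolate and ends at a tertiary aldol whose alpha-carbon is quaternary, so it cannot dehydrate and reverts, whereas the six-membered path drains into the dienone; acid is avoided because a 1,4-diketone would cyclise to a furan. New stereocentres arise at C3 and C4a (the Michael step should place the new chain trans to the C5 isopropyl group, C3 is uncontrolled); both are epimerisable and both disappear on aromatisation, so no control is needed, while C5 is not enolisable and keeps the carvone configuration. The step needs alpha' rather than gamma enolisation of 2, secured by the kinetic base, 1,4- rather than 1,2-addition, secured by the unhindered terminal methylene, and a short, cold, oxygen-free aldol stage so that 8 is collected before base moves its double bonds into the ring and aromatises it without control at C8.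

Step 5
Reactants: 8 bis-dienone
Product: 9 (5S,5'S)-3,3',8,8'-tetramethyl-5,5'-di(propan-2-yl)-2,2'-bis(trimethylsilyloxy)-4,4',4a,4a',5,5',6,6'-octahydro-1,1'-binaphthalene (bis(silyl enol ether); C4a epimer mixture)
Conditions: LiN(i-Pr)2 (2.5 equiv), THF, −78 °C; Me3SiCl, −78 → 0 °C
Reagents that add atoms: chlorotrimethylsilane, C[Si](C)(C)Cl
Why: Kinetic deprotonation of a conjugated ketone by a lithium amide takes the alpha'-hydrogen (C3–H, reached through the lithium-bound carbonyl) rather than the gamma (C4a) or epsilon (C6) hydrogens, and O-silylation fixes the cross-conjugated C3=C2 enol ether in both halves. The C3 stereocentres vanish here, so the mixture narrows to C4a epimers.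

Step 6
Reactants: 9 bis(silyl enol ether)
Product: 10 (5S,5'S)-3,3',8,8'-tetramethyl-5,5'-di(propan-2-yl)-5,5',6,6'-tetrahydro-[1,1'-binaphthalene]-2,2'-diol (bis(dihydronaphthol))
Conditions: Pd(OAc)2 (2.2 equiv), MeCN, 25 °C, argon
Reagents that add atoms: none
Why: Saegusa–Ito oxidation: divalent palladium exchanges with silicon to give the C3 palladium enolate, beta-hydride elimination toward C4 installs C3=C4 (elimination toward the methyl group would give an exocyclic isomer that ends at the same product), and the resulting 4a-H cyclohexa-2,5-dienone tautomerises at once to the phenol. C7=C8 lies outside the enolate and is kept; DDQ is avoided because it would carry the 5,6-dihydronaphthalene on to a naphthalene and erase C5.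

Step 7
Reactants: 10 bis(dihydronaphthol)
Product: 11 (5S,5'S,8S,8'S)-3,3',8,8'-tetramethyl-5,5'-di(propan-2-yl)-5,5',6,6',7,7',8,8'-octahydro-[1,1'-binaphthalene]-2,2'-diol (target)
Conditions: H2 (50 bar), [Ir(cod)(t-Bu-PHOX)]BArF (4 mol %, matched ligand enantiomer), CH2Cl2, 25 °C
Reagents that add atoms: none
Why: Iridium-catalysed asymmetric hydrogenation of a trisubstituted cyclic aryl alkene (the 1-methyl-3,4-dihydronaphthalene class). The C5 isopropyl group sits pseudoaxial to avoid allylic strain with C4–H and shields its own face of C7=C8, so hydrogen should add anti to it and leave the C8 methyl cis to isopropyl (8S). The ligand enantiomer used is the one whose preference coincides with this substrate bias, so both controls point the same way in both halves.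

## Compound list

1 | (R)-(−)-carvone, (5R)-2-methyl-5-(prop-1-en-2-yl)cyclohex-2-en-1-one | CC1=CC[C@H](CC1=O)C(C)=C | starting material
2 | (5R)-2-methyl-5-(propan-2-yl)cyclohex-2-en-1-one (carvotanacetone) | CC1=CC[C@H](CC1=O)C(C)C | intermediate
3 | succinyl chloride (butanedioyl dichloride) | O=C(Cl)CCC(=O)Cl | starting material
4 | N,N'-dimethoxy-N,N'-dimethylbutanediamide | CON(C)C(=O)CCC(=O)N(C)OC | intermediate
5 | isopropenylmagnesium bromide (prop-1-en-2-ylmagnesium bromide) | CC(=C)[Mg]Br | starting material
6 | 2,7-dimethylocta-1,7-diene-3,6-dione | CC(=C)C(=O)CCC(=O)C(C)=C | intermediate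
7 | 2,7-dimethyl-1,8-bis[(6S)-3-methyl-2-oxo-6-(propan-2-yl)cyclohex-3-en-1-yl]octane-3,6-dione (epimer mixture at ring C1 and chain C2/C7) | CC1=CC[C@@H](C(C)C)C(CC(C)C(=O)CCC(=O)C(C)CC2C(=O)C(C)=CC[C@H]2C(C)C)C1=O | intermediate
8 | (5S,5'S)-3,3',8,8'-tetramethyl-5,5'-di(propan-2-yl)-4,4',4a,4a',5,5',6,6'-octahydro-[1,1'-binaphthalene]-2,2'(3H,3'H)-dione (C3/C4a epimer mixture) | CC1CC2C(=C(C3=C4C(C)=CC[C@@H](C(C)C)C4CC(C)C3=O)C1=O)C(C)=CC[C@H]2C(C)C | intermediate
9 | (5S,5'S)-3,3',8,8'-tetramethyl-5,5'-di(propan-2-yl)-2,2'-bis(trimethylsilyloxy)-4,4',4a,4a',5,5',6,6'-octahydro-1,1'-binaphthalene (C4a epimer mixture) | CC1=C(O[Si](C)(C)C)C(C3=C4C(C)=CC[C@@H](C(C)C)C4CC(C)=C3O[Si](C)(C)C)=C2C(C)=CC[C@@H](C(C)C)C2C1 | intermediate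
10 | (5S,5'S)-3,3',8,8'-tetramethyl-5,5'-di(propan-2-yl)-5,5',6,6'-tetrahydro-[1,1'-binaphthalene]-2,2'-diol | Cc1cc2c(c(-c3c(O)c(C)cc4c3C(C)=CC[C@H]4C(C)C)c1O)C(C)=CC[C@H]2C(C)C | intermediate
11 | (5S,5'S,8S,8'S)-3,3',8,8'-tetramethyl-5,5'-di(propan-2-yl)-5,5',6,6',7,7',8,8'-octahydro-[1,1'-binaphthalene]-2,2'-diol | Cc1cc2c(c(-c3c(O)c(C)cc4c3[C@@H](C)CC[C@H]4C(C)C)c1O)[C@@H](C)CC[C@H]2C(C)C | target

## Step count and least certain steps

Total step count: 7. Longest linear sequence: 6 steps (3 → 4 → 6 → 8 → 9 → 10 → 11); the carvone branch (1 → 2) joins at step 4.

**Step 4 (key step).** Three processes could divert it: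
- closure of a C3 enolate onto C7 of its own enone (bicyclo[2.2.2]octanone formation), either before the cold quench or during the basic aldol stage;
- stalling of the second condensation because of crowding at the forming C1–C1' junction;
- base-mediated double-bond migration into the ring, which would aromatise without control at C8.

Within the step, the first is countered by replacing KOH with pyrrolidinium acetate, which enolises the C2 ketone as the less substituted enamine toward C1 only.

The fallback gives up the twofold annulation and makes the biaryl bond last. It sets out from 2. The same lithium enolate is added to commercial 3-methylbut-3-en-2-one and the adduct is condensed with KOH in MeOH to (5S)-3,8-dimethyl-5-(propan-2-yl)-4,4a,5,6-tetrahydronaphthalen-2(3H)-one F1, a single annulation without the 1,4-diketone and without the crowded junction. LiN(i-Pr)2 and Me3SiCl give the trimethylsilyl dienol ether F2, and Pd(OAc)2 in MeCN gives (5S)-3,8-dimethyl-5-(propan-2-yl)-5,6-dihydronaphthalen-2-ol F3. Hydrogenation with the same iridium catalyst, now on an unhindered alkene, gives (5S,8S)-3,8-dimethyl-5-(propan-2-yl)-5,6,7,8-tetrahydronaphthalen-2-ol F4. Oxidative phenol coupling of F4 with (t-BuO)2 in chlorobenzene at 140 °C then joins C1 to C1', since C1 is the only free ortho position and the para position is the ring fusion. This comes back to the route at 11.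

**Step 7.** The reduction may stall because the alkene carbon C8 lies peri to the biaryl axis and the free phenols can slow a cationic catalyst, or the facial selectivity may differ between rotamers about the axis. The fallback is an ionic hydrogenation, which sets out from 10 and comes back at 11. With Et3SiH and CF3CO2H in CH2Cl2 at 0 °C, protonation at the accessible C7 gives the tertiary benzylic cation at C8, and the small silane delivers hydride anti to the pseudoaxial isopropyl group. Reversible capture of the cation by the neighbouring phenol oxygen does not divert the reduction. No new compound is made on this way (F0).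

**Step 6.** Palladium may dehydrogenate the 5,6-dihydronaphthalene further toward a naphthalene, with loss of C5, or palladium hydride may shift C7=C8. The fallback is metal-free and sets out from 9. PhSeCl in CH2Cl2 at −78 °C converts both silyl enol ethers into the alpha-selanyl ketone, (5S,5'S)-3,3',8,8'-tetramethyl-3,3'-bis(phenylselanyl)-5,5'-di(propan-2-yl)-4,4',4a,4a',5,5',6,6'-octahydro-[1,1'-binaphthalene]-2,2'(3H,3'H)-dione F5. H2O2 and pyridine at 0 °C then trigger selenoxide syn-elimination and tautomerisation. This comes back at 10.

**Step 5.** Deprotonation may take place at C6 or C4a (extended enolates) or stop after one half, because both carbonyls are shielded. The fallback avoids a preformed enolate. It sets out from 8 and comes back at 10 by direct aerobic dehydrogenation: Pd(O2CCF3)2 (catalytic), 2-(dimethylamino)pyridine, TsOH, O2, DMSO, 80 °C, the known conversion of cyclohexenones into phenols. No new compound is made on this way (F0).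

## Further compounds

F1 | step 4 | (5S)-3,8-dimethyl-5-(propan-2-yl)-4,4a,5,6-tetrahydronaphthalen-2(3H)-one (C3/C4a epimer mixture) | CC1CC2C(=CC1=O)C(C)=CC[C@H]2C(C)C
F2 | step 4 | trimethyl{[(5S)-3,8-dimethyl-5-(propan-2-yl)-4,4a,5,6-tetrahydronaphthalen-2-yl]oxy}silane | CC1=C(O[Si](C)(C)C)C=C2C(C)=CC[C@@H](C(C)C)C2C1
F3 | step 4 | (5S)-3,8-dimethyl-5-(propan-2-yl)-5,6-dihydronaphthalen-2-ol | Cc1cc2c(cc1O)C(C)=CC[C@H]2C(C)C
F4 | step 4 | (5S,8S)-3,8-dimethyl-5-(propan-2-yl)-5,6,7,8-tetrahydronaphthalen-2-ol | Cc1cc2c(cc1O)[C@@H](C)CC[C@H]2C(C)C
F0 | step 7 | none | none
F5 | step 6 | (5S,5'S)-3,3',8,8'-tetramethyl-3,3'-bis(phenylselanyl)-5,5'-di(propan-2-yl)-4,4',4a,4a',5,5',6,6'-octahydro-[1,1'-binaphthalene]-2,2'(3H,3'H)-dione | CC1([Se]c6ccccc6)CC2C(=C(C3=C4C(C)=CC[C@@H](C(C)C)C4CC(C)([Se]c5ccccc5)C3=O)C1=O)C(C)=CC[C@H]2C(C)C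
F0 | step 5 | none | none
A1 | alternative 1 | (5S,5'S)-2,2'-dimethoxy-3,3'-dimethyl-8,8'-dimethylidene-5,5'-di(propan-2-yl)-5,5',6,6',7,7',8,8'-octahydro-1,1'-binaphthalene | Cc1cc2c(c(-c3c(OC)c(C)cc4c3C(=C)CC[C@H]4C(C)C)c1OC)C(=C)CC[C@H]2C(C)C
A2 | alternative 1 | 6,6'-dimethoxy-5,5'-dimethyl-3,3'-bis[(3S)-2-methylhept-6-en-3-yl]-[1,1'-biphenyl]-2,2'-diyl bis(trifluoromethanesulfonate) | Cc1cc([C@@H](CCC=C)C(C)C)c(OS(=O)(=O)C(F)(F)F)c(-c2c(OC)c(C)cc([C@@H](CCC=C)C(C)C)c2OS(=O)(=O)C(F)(F)F)c1OC
A3 | alternative 2 | 9,9-di(propan-2-yloxy)-9-silafluorene bearing both tetralin rings (target with silicon bridging C2 and C2') | Cc1cc2c(c3c1[Si](OC(C)C)(OC(C)C)c1c(C)cc4c(c1-3)[C@@H](C)CC[C@H]4C(C)C)[C@@H](C)CC[C@H]2C(C)C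
A4 | alternative 2 | (3S,6S,11S,14S)-6,11-dimethyl-3,14-di(propan-2-yl)hexadeca-1,7,9,15-tetrayne | C#C[C@H](C(C)C)CC[C@H](C)C#CC#C[C@@H](C)CC[C@@H](C(C)C)C#C
A5 | alternative 2 | di(propan-2-yloxy)di(prop-1-yn-1-yl)silane | CC#C[Si](OC(C)C)(OC(C)C)C#CC
A6 | alternative 3 | 1,1'-[(5S,5'S,8S,8'S)-3,3',8,8'-tetramethyl-5,5'-di(propan-2-yl)-5,5',6,6',7,7',8,8'-octahydro-[1,1'-binaphthalene]-2,2'-diyl]di(ethan-1-one) | Cc1cc2c(c(-c3c(C(C)=O)c(C)cc4c3[C@@H](C)CC[C@H]4C(C)C)c1C(C)=O)[C@@H](C)CC[C@H]2C(C)C
A7 | alternative 3 | octa-3,5-diyne-2,7-dione | CC(=O)C#CC#CC(C)=O
A8 | alternative 3 | (3S,6S)-3-methyl-1-[(1E)-prop-1-en-1-yl]-6-(propan-2-yl)cyclohex-1-ene | C/C=C/C1=C[C@@H](C)CC[C@H]1C(C)C
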